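**Plan**
Atom labels used throughout: ring C1 (CHOAc), C2 (CH2), C3 (CHBr), C4 (CMe2), C5H=C6; side chain C7 (CHBr), C8 (CH2Cl).
Cuts, in retrosynthetic order: C7–Br, C1–OAc and C3–Br (traced back to the epimeric C–OH, C–OH and C–B), C8–Cl (to a methyl ketone), then C1–C6 together with C5=C6, then the two aldehyde C=O bonds (to terminal alkenes), C1–C2 and the two C–B bonds.
Enabling feature: in the only ring, the cyclohexene, C6 is attached to the carbinol carbon C1, to the alkene CH C5 and to the exocyclic C7. This is the pattern that the carbon between P and C=O of a keto phosphonate leaves after one aldol addition and one olefination, so C1 and C5 are the aldehyde carbons of a 1,5-dialdehyde.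
Forward order: the open chain C1–C5 (7) is assembled first (diboration, vinyl coupling, ozonolysis), the six-membered ring then arises in one step from 7 and phosphonate 8, and the side chain and the three C–heteroatom bonds are adjusted last.
Stereochemistry: C3 from ligand-controlled diboration (R as C–B, inverted to S on bromination); C1 from the annulation (S, cis to boron), inverted to R by Mitsunobu acetylation; C7 from a CBS reduction (S), inverted to R by Appel bromination.

Key step: step 3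

Assumption: the (R,R)-configured TADDOL phosphonite is taken to give the (2R)-bis(boronate) 4; the sense is checked on the diol from an oxidised aliquot, and the (S,S)-ligand is used if it proves opposite.

**Route**

Step 1
Reactants: 1 3,3-dimethylpenta-1,4-diene; 2 bis(pinacolato)diboron; 3 vinyl bromide
Product: 5 2-[(4R)-3,3-dimethylhepta-1,6-dien-4-yl]-4,4,5,5-tetramethyl-1,3,2-dioxaborolane, via bis(boronate) 4 (not isolated)
Conditions: 1 (3 equiv), Pt(dba)3 (1 mol %), (R,R)-3,5-diisopropylphenyl-TADDOL phenylphosphonite (1.2 mol %), THF, 60 °C; excess 1 evaporated; then 3 (1 M in THF), Pd(OAc)2 (1 mol %), RuPhos (1 mol %), KOH, THF/H2O, 70 °C, sealed vessel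
Reagents that add atoms: none
Why: Platinum-catalysed enantioselective diboration of one of the two equivalent vinyl groups of 1 (used in excess to suppress double diboration) sets the boron-bearing centre C3 under ligand control, and the vicinal bis(boronate) then undergoes the known neighbour-accelerated Suzuki–Miyaura coupling at its primary C–B bond only, so the secondary boronate and its configuration are untouched.

Step 2
Reactants: 5 2-[(4R)-3,3-dimethylhepta-1,6-dien-4-yl]-4,4,5,5-tetramethyl-1,3,2-dioxaborolane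
Product: 7 (3R)-2,2-dimethyl-3-(4,4,5,5-tetramethyl-1,3,2-dioxaborolan-2-yl)pentanedial, via bis-ozonide 6 (not isolated)
Conditions: O3, CH2Cl2, −78 °C; then Me2S, −78 °C to rt; water wash, used crude
Reagents that add atoms: ozone, [O-][O+]=O
Why: Ozonolysis with reductive work-up cleaves both monosubstituted alkenes while an alkyl pinacol boronate is inert to ozone at −78 °C; the formaldehyde co-product is washed out so that it cannot consume 8 in the next step.

Step 3
Reactants: 7 (3R)-2,2-dimethyl-3-(4,4,5,5-tetramethyl-1,3,2-dioxaborolan-2-yl)pentanedial; 8 dimethyl (2-oxopropyl)phosphonate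
Product: 11 1-[(4R,6S)-6-hydroxy-3,3-dimethyl-4-(4,4,5,5-tetramethyl-1,3,2-dioxaborolan-2-yl)cyclohex-1-en-1-yl]ethan-1-one, via aldol adduct 9 (not isolated), via cyclic hydroxy phosphonate 10 (not isolated)
Conditions: 8 (1.1 equiv), K2CO3 (3 equiv), H2O/THF, 0 °C to rt
Reagents that add atoms: none
Why: Carbonate deprotonates 8 and the stabilised carbanion adds reversibly to the unhindered C1 aldehyde to give 9, whose hydroxyl stays protonated in water (and can rest on the C3 boron as a five-membered borate), so no olefination occurs there; a second deprotonation at C6 and a 6-(enolexo)-exo-trig addition to the non-enolisable C5 aldehyde close the only ring (10), and the C5 alkoxide, born next to phosphorus, collapses through an oxaphosphetane with loss of dimethyl phosphate to form C5=C6. The closest known reaction type is the tandem aldol/intramolecular Horner–Wadsworth–Emmons annulation of glutaraldehyde with phosphonates in aqueous K2CO3, which gives 6-hydroxycyclohex-1-enyl carbonyl compounds. The new stereocentre C1 is controlled by the resident C3 centre: because the first aldol is reversible, material should drain through the chair-like closure that holds C1–OH and C3–boron equatorial, i.e. cis (1S with 3R). The step needs regioselectivity (aldol at C1, olefination at C5), and this is secured by the steric contrast between the CH2-flanked C1 aldehyde and the neopentyl C5 aldehyde, which fixes the order of the two additions. It also needs a C3 substituent that survives base beside an enolisable aldehyde, which the boronate does where a bromide would be eliminated.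

Step 4
Reactants: 11 1-[(4R,6S)-6-hydroxy-3,3-dimethyl-4-(4,4,5,5-tetramethyl-1,3,2-dioxaborolan-2-yl)cyclohex-1-en-1-yl]ethan-1-one
Product: 12 1-[(4R,6S)-3,3-dimethyl-4-(4,4,5,5-tetramethyl-1,3,2-dioxaborolan-2-yl)-6-[(triethylsilyl)oxy]cyclohex-1-en-1-yl]ethan-1-one
Conditions: Et3SiCl, imidazole, DMF, 0 °C to rt
Reagents that add atoms: chlorotriethylsilane, CC[Si](Cl)(CC)CC
Why: Standard silylation of a secondary allylic alcohol; the triethylsilyl ether masks C1–OH during enolisation, reduction and the aryllithium step and can later be removed in the presence of a tert-butyldimethylsilyl ether.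

Step 5
Reactants: 12 1-[(4R,6S)-3,3-dimethyl-4-(4,4,5,5-tetramethyl-1,3,2-dioxaborolan-2-yl)-6-[(triethylsilyl)oxy]cyclohex-1-en-1-yl]ethan-1-one
Product: 14 2-chloro-1-[(4R,6S)-3,3-dimethyl-4-(4,4,5,5-tetramethyl-1,3,2-dioxaborolan-2-yl)-6-[(triethylsilyl)oxy]cyclohex-1-en-1-yl]ethan-1-one, via silyl enol ether 13 (not isolated)
Conditions: LiN(SiMe3)2, Me3SiCl, THF, −78 °C; then NCS, −78 to 0 °C
Reagents that add atoms: N-chlorosuccinimide, O=C1CCC(=O)N1Cl
Why: Enolisation can only occur at the methyl group because C4 carries no hydrogen, and the resulting 2-silyloxydiene is chlorinated at its CH2 terminus by NCS (α-halogenation of a silyl enol ether), which avoids dichlorination.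

Step 6
Reactants: 14 2-chloro-1-[(4R,6S)-3,3-dimethyl-4-(4,4,5,5-tetramethyl-1,3,2-dioxaborolan-2-yl)-6-[(triethylsilyl)oxy]cyclohex-1-en-1-yl]ethan-1-one
Product: 15 (1S)-2-chloro-1-[(4R,6S)-3,3-dimethyl-4-(4,4,5,5-tetramethyl-1,3,2-dioxaborolan-2-yl)-6-[(triethylsilyl)oxy]cyclohex-1-en-1-yl]ethan-1-ol
Conditions: (S)-Me-CBS oxazaborolidine (20 mol %), BH3·SMe2, THF, −20 °C; MeOH quench
Reagents that add atoms: none
Why: Corey–Bakshi–Shibata reduction in which the substituted cyclohexenyl group is the large and CH2Cl the small substituent, so the (S)-catalyst should deliver hydride to give the (S)-chlorohydrin at C7 under catalyst control, as with aryl chloromethyl ketones.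

Step 7
Reactants: 15 (1S)-2-chloro-1-[(4R,6S)-3,3-dimethyl-4-(4,4,5,5-tetramethyl-1,3,2-dioxaborolan-2-yl)-6-[(triethylsilyl)oxy]cyclohex-1-en-1-yl]ethan-1-ol
Product: 16 tert-butyl{(1S)-2-chloro-1-[(4R,6S)-3,3-dimethyl-4-(4,4,5,5-tetramethyl-1,3,2-dioxaborolan-2-yl)-6-[(triethylsilyl)oxy]cyclohex-1-en-1-yl]ethoxy}dimethylsilane
Conditions: t-BuMe2SiOTf, 2,6-lutidine, CH2Cl2, −78 to 0 °C
Reagents that add atoms: tert-butyldimethylsilyl trifluoromethanesulfonate, CC(C)(C)[Si](C)(C)OS(=O)(=O)C(F)(F)F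
Why: Silylation of the hindered secondary alcohol with the silyl triflate removes the last acidic proton before the aryllithium step and gives a silyl ether that outlasts the triethylsilyl group.

Step 8
Reactants: 16 tert-butyl{(1S)-2-chloro-1-[(4R,6S)-3,3-dimethyl-4-(4,4,5,5-tetramethyl-1,3,2-dioxaborolan-2-yl)-6-[(triethylsilyl)oxy]cyclohex-1-en-1-yl]ethoxy}dimethylsilane
Product: 18 {[(1S,5S)-5-bromo-2-[(1S)-1-[(tert-butyldimethylsilyl)oxy]-2-chloroethyl]-4,4-dimethylcyclohex-2-en-1-yl]oxy}triethylsilane, via boron ate complex 17 (not isolated)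
Conditions: 3,5-(CF3)2C6H3Li (from 3,5-(CF3)2C6H3Br and n-BuLi), THF, −78 °C; then NBS, THF, −78 °C to rt
Reagents that add atoms: N-bromosuccinimide, O=C1CCC(=O)N1Br
Why: Stereoinvertive bromodeboronation of a secondary alkyl pinacol boronate through its aryl ate complex, in which NBS attacks the C3–B bond from the rear (SE2 with inversion) and turns (3R)-C–B into (3S)-C–Br; no carbonyl or acidic hydrogen is present and the primary chloride is inert at −78 °C.

Step 9
Reactants: 18 {[(1S,5S)-5-bromo-2-[(1S)-1-[(tert-butyldimethylsilyl)oxy]-2-chloroethyl]-4,4-dimethylcyclohex-2-en-1-yl]oxy}triethylsilane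
Product: 19 (1S,5S)-5-bromo-2-[(1S)-1-[(tert-butyldimethylsilyl)oxy]-2-chloroethyl]-4,4-dimethylcyclohex-2-en-1-ol
Conditions: PPTS, MeOH/CH2Cl2, 0 °C to rt
Reagents that add atoms: none
Why: Mild acid methanolysis removes a secondary triethylsilyl ether much faster than the bulkier tert-butyldimethylsilyl ether, which differentiates the two allylic hydroxyls.

Step 10
Reactants: 19 (1S,5S)-5-bromo-2-[(1S)-1-[(tert-butyldimethylsilyl)oxy]-2-chloroethyl]-4,4-dimethylcyclohex-2-en-1-ol
Product: 20 (1R,5S)-5-bromo-2-[(1S)-1-[(tert-butyldimethylsilyl)oxy]-2-chloroethyl]-4,4-dimethylcyclohex-2-en-1-yl acetate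
Conditions: PPh3, DIAD, AcOH, THF, 0 °C to rt
Reagents that add atoms: acetic acid, CC(=O)O
Why: Mitsunobu esterification inverts C1 from S to R by SN2 displacement of the oxyphosphonium by acetate, attack at the other allylic terminus C5 being blocked by the adjacent quaternary C4.

Step 11
Reactants: 20 (1R,5S)-5-bromo-2-[(1S)-1-[(tert-butyldimethylsilyl)oxy]-2-chloroethyl]-4,4-dimethylcyclohex-2-en-1-yl acetate
Product: 21 (1R,5S)-5-bromo-2-[(1S)-2-chloro-1-hydroxyethyl]-4,4-dimethylcyclohex-2-en-1-yl acetate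
Conditions: HF·pyridine, THF/pyridine, 0 °C to rt
Reagents that add atoms: none
Why: Acidic fluoride cleaves the silyl ether without forming an alkoxide, so neither acetate migration nor epoxide closure onto CH2Cl should occur.

Step 12
Reactants: 21 (1R,5S)-5-bromo-2-[(1S)-2-chloro-1-hydroxyethyl]-4,4-dimethylcyclohex-2-en-1-yl acetate
Product: 22 (1R,5S)-5-bromo-2-[(1R)-1-bromo-2-chloroethyl]-4,4-dimethylcyclohex-2-en-1-yl acetate
Conditions: CBr4, PPh3, CH2Cl2, 0 °C
Reagents that add atoms: tetrabromomethane, BrC(Br)(Br)Br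
Why: Appel bromination in which bromide displaces the oxyphosphonium at C7 with inversion (S to R), the electron-withdrawing CH2Cl disfavouring ionisation and the quaternary C4 disfavouring allylic transposition to C5.

**Compound list**
1 | 3,3-dimethylpenta-1,4-diene | C=CC(C)(C)C=C | starting material
2 | bis(pinacolato)diboron | CC1(C)OB(OC1(C)C)B1OC(C)(C)C(C)(C)O1 | starting material
3 | vinyl bromide (bromoethene) | C=CBr | starting material
4 | 2,2'-[(2R)-3,3-dimethylpent-4-ene-1,2-diyl]bis(4,4,5,5-tetramethyl-1,3,2-dioxaborolane) | CC1(C)OB(C[C@@H](B2OC(C)(C)C(C)(C)O2)C(C)(C)C=C)OC1(C)C | intermediate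
5 | 2-[(4R)-3,3-dimethylhepta-1,6-dien-4-yl]-4,4,5,5-tetramethyl-1,3,2-dioxaborolane | C=CC[C@@H](B1OC(C)(C)C(C)(C)O1)C(C)(C)C=C | intermediate
6 | 2-[(2R)-3-methyl-1,3-bis(1,2,4-trioxolan-3-yl)butan-2-yl]-4,4,5,5-tetramethyl-1,3,2-dioxaborolane (bis-ozonide of 5; trioxolane carbons of undefined configuration) | C1(C[C@@H](B2OC(C)(C)C(C)(C)O2)C(C)(C)C2OCOO2)OCOO1 | intermediate
7 | (3R)-2,2-dimethyl-3-(4,4,5,5-tetramethyl-1,3,2-dioxaborolan-2-yl)pentanedial | O=CC[C@@H](B1OC(C)(C)C(C)(C)O1)C(C)(C)C=O | intermediate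
8 | dimethyl (2-oxopropyl)phosphonate | COP(=O)(CC(C)=O)OC | starting material
9 | dimethyl [(6R)-4-hydroxy-7,7-dimethyl-2,8-dioxo-6-(4,4,5,5-tetramethyl-1,3,2-dioxaborolan-2-yl)octan-3-yl]phosphonate (chain C3 and C4 not fixed, equilibrating) | CC(=O)C(P(=O)(OC)OC)C(O)C[C@@H](B1OC(C)(C)C(C)(C)O1)C(C)(C)C=O | intermediate
10 | dimethyl [(4R,6S)-1-acetyl-2,6-dihydroxy-3,3-dimethyl-4-(4,4,5,5-tetramethyl-1,3,2-dioxaborolan-2-yl)cyclohexyl]phosphonate (ring C1 and C2 not fixed, lost on elimination) | CC(=O)C1(P(=O)(OC)OC)[C@@H](O)C[C@@H](B2OC(C)(C)C(C)(C)O2)C(C)(C)C1O | intermediate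
11 | 1-[(4R,6S)-6-hydroxy-3,3-dimethyl-4-(4,4,5,5-tetramethyl-1,3,2-dioxaborolan-2-yl)cyclohex-1-en-1-yl]ethan-1-one | O[C@H]1C[C@@H](B2OC(C)(C)C(C)(C)O2)C(C)(C)C=C1C(C)=O | intermediate
12 | 1-[(4R,6S)-3,3-dimethyl-4-(4,4,5,5-tetramethyl-1,3,2-dioxaborolan-2-yl)-6-[(triethylsilyl)oxy]cyclohex-1-en-1-yl]ethan-1-one | CC[Si](CC)(CC)O[C@H]1C[C@@H](B2OC(C)(C)C(C)(C)O2)C(C)(C)C=C1C(C)=O | intermediate
13 | triethyl{[(1S,5R)-4,4-dimethyl-5-(4,4,5,5-tetramethyl-1,3,2-dioxaborolan-2-yl)-2-{1-[(trimethylsilyl)oxy]ethenyl}cyclohex-2-en-1-yl]oxy}silane | CC[Si](CC)(CC)O[C@H]1C[C@@H](B2OC(C)(C)C(C)(C)O2)C(C)(C)C=C1C(=C)O[Si](C)(C)C | intermediate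
14 | 2-chloro-1-[(4R,6S)-3,3-dimethyl-4-(4,4,5,5-tetramethyl-1,3,2-dioxaborolan-2-yl)-6-[(triethylsilyl)oxy]cyclohex-1-en-1-yl]ethan-1-one | CC[Si](CC)(CC)O[C@H]1C[C@@H](B2OC(C)(C)C(C)(C)O2)C(C)(C)C=C1C(=O)CCl | intermediate
15 | (1S)-2-chloro-1-[(4R,6S)-3,3-dimethyl-4-(4,4,5,5-tetramethyl-1,3,2-dioxaborolan-2-yl)-6-[(triethylsilyl)oxy]cyclohex-1-en-1-yl]ethan-1-ol | CC[Si](CC)(CC)O[C@H]1C[C@@H](B2OC(C)(C)C(C)(C)O2)C(C)(C)C=C1[C@H](O)CCl | intermediate
16 | tert-butyl{(1S)-2-chloro-1-[(4R,6S)-3,3-dimethyl-4-(4,4,5,5-tetramethyl-1,3,2-dioxaborolan-2-yl)-6-[(triethylsilyl)oxy]cyclohex-1-en-1-yl]ethoxy}dimethylsilane | CC[Si](CC)(CC)O[C@H]1C[C@@H](B2OC(C)(C)C(C)(C)O2)C(C)(C)C=C1[C@H](O[Si](C)(C)C(C)(C)C)CCl | intermediate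
17 | lithium [3,5-bis(trifluoromethyl)phenyl] borate (ate complex) of 16, aryl group added to boron, carbon configurations as in 16 | [Li+].CC[Si](CC)(CC)O[C@H]1C[C@@H]([B-]2(OC(C)(C)C(C)(C)O2)c2cc(cc(c2)C(F)(F)F)C(F)(F)F)C(C)(C)C=C1[C@H](O[Si](C)(C)C(C)(C)C)CCl | intermediate
18 | {[(1S,5S)-5-bromo-2-[(1S)-1-[(tert-butyldimethylsilyl)oxy]-2-chloroethyl]-4,4-dimethylcyclohex-2-en-1-yl]oxy}triethylsilane | CC[Si](CC)(CC)O[C@H]1C[C@H](Br)C(C)(C)C=C1[C@H](O[Si](C)(C)C(C)(C)C)CCl | intermediate
19 | (1S,5S)-5-bromo-2-[(1S)-1-[(tert-butyldimethylsilyl)oxy]-2-chloroethyl]-4,4-dimethylcyclohex-2-en-1-ol | O[C@H]1C[C@H](Br)C(C)(C)C=C1[C@H](O[Si](C)(C)C(C)(C)C)CCl | intermediate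
20 | (1R,5S)-5-bromo-2-[(1S)-1-[(tert-butyldimethylsilyl)oxy]-2-chloroethyl]-4,4-dimethylcyclohex-2-en-1-yl acetate | CC(=O)O[C@@H]1C[C@H](Br)C(C)(C)C=C1[C@H](O[Si](C)(C)C(C)(C)C)CCl | intermediate
21 | (1R,5S)-5-bromo-2-[(1S)-2-chloro-1-hydroxyethyl]-4,4-dimethylcyclohex-2-en-1-yl acetate | CC(=O)O[C@@H]1C[C@H](Br)C(C)(C)C=C1[C@H](O)CCl | intermediate
22 | (1R,5S)-5-bromo-2-[(1R)-1-bromo-2-chloroethyl]-4,4-dimethylcyclohex-2-en-1-yl acetate (CNP0213819.1) | CC(=O)O[C@@H]1C[C@H](Br)C(C)(C)C=C1[C@@H](Br)CCl | target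

**Count**
Total steps: 12. Longest linear sequence: 12 steps (1 to 22).

**Steps most likely to fail**

Step 3. What may go wrong: ring closure may outrun reversal of the first aldol, so that C1 is set by weak open-chain induction from C3 and the C1 epimer accumulates. The fallback sets out from 7 and 8 and comes back at 11. The annulation is run as before and the epimer 1-[(4R,6R)-6-hydroxy-3,3-dimethyl-4-(4,4,5,5-tetramethyl-1,3,2-dioxaborolan-2-yl)cyclohex-1-en-1-yl]ethan-1-one F1 is separated from 11. It is esterified with inversion (4-nitrobenzoic acid, PPh3, DIAD, THF, 0 °C) to (1S,5R)-2-acetyl-4,4-dimethyl-5-(4,4,5,5-tetramethyl-1,3,2-dioxaborolan-2-yl)cyclohex-2-en-1-yl 4-nitrobenzoate F2, and methanolysis (K2CO3 cat., MeOH, 0 °C) returns 11. C1 is then set by an SN2 inversion and not by the ring closure; attack at C5 is again blocked by C4.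

Step 8. What may go wrong: slow ate-complex formation at the boron next to the quaternary C4, or a single-electron bromination pathway, with loss of configuration at C3 or elimination. The fallback sets out from 16 and comes back at 18. Oxidation (NaBO3·4H2O, THF/H2O, rt) replaces boron by hydroxyl with retention to give (1R,5S)-4-[(1S)-1-[(tert-butyldimethylsilyl)oxy]-2-chloroethyl]-2,2-dimethyl-5-[(triethylsilyl)oxy]cyclohex-3-en-1-ol F3. Deoxybromination with inversion (CBr4, PPh3, 2,6-lutidine, toluene, 60 °C) then leads to 18. The C3 configuration rests on two classical operations (retention, then SN2 inversion) and no ate complex is needed; the displacement at this neopentyl-type carbinol is expected to be slow.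

Step 10. What may go wrong: elimination of the oxyphosphonium towards C2 or incomplete inversion at the hindered allylic carbinol. The fallback sets out from 19 and comes back at 20. Oxidation (Dess–Martin periodinane, CH2Cl2, 0 °C, no amine) gives (5S)-5-bromo-2-[(1S)-1-[(tert-butyldimethylsilyl)oxy]-2-chloroethyl]-4,4-dimethylcyclohex-2-en-1-one F4, used at once because it is a β-bromo ketone. Catalyst-controlled reduction ((S)-Me-CBS oxazaborolidine, BH3·SMe2, THF, −20 °C, alkene side as the large group) should give (1R,5S)-5-bromo-2-[(1S)-1-[(tert-butyldimethylsilyl)oxy]-2-chloroethyl]-4,4-dimethylcyclohex-2-en-1-ol F5. Plain acetylation with retention (Ac2O, pyridine, DMAP, CH2Cl2, 0 °C) gives 20. C1 is reset through the ketone under reagent control and no displacement at C1 is required.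

**Further compounds**
F1 | step 3 | 1-[(4R,6R)-6-hydroxy-3,3-dimethyl-4-(4,4,5,5-tetramethyl-1,3,2-dioxaborolan-2-yl)cyclohex-1-en-1-yl]ethan-1-one | O[C@@H]1C[C@@H](B2OC(C)(C)C(C)(C)O2)C(C)(C)C=C1C(C)=O
F2 | step 3 | (1S,5R)-2-acetyl-4,4-dimethyl-5-(4,4,5,5-tetramethyl-1,3,2-dioxaborolan-2-yl)cyclohex-2-en-1-yl 4-nitrobenzoate | O=C(O[C@H]1C[C@@H](B2OC(C)(C)C(C)(C)O2)C(C)(C)C=C1C(C)=O)c1ccc(cc1)[N+](=O)[O-]
F3 | step 8 | (1R,5S)-4-[(1S)-1-[(tert-butyldimethylsilyl)oxy]-2-chloroethyl]-2,2-dimethyl-5-[(triethylsilyl)oxy]cyclohex-3-en-1-ol | CC[Si](CC)(CC)O[C@H]1C[C@@H](O)C(C)(C)C=C1[C@H](O[Si](C)(C)C(C)(C)C)CCl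
F4 | step 10 | (5S)-5-bromo-2-[(1S)-1-[(tert-butyldimethylsilyl)oxy]-2-chloroethyl]-4,4-dimethylcyclohex-2-en-1-one | O=C1C[C@H](Br)C(C)(C)C=C1[C@H](O[Si](C)(C)C(C)(C)C)CCl
F5 | step 10 | (1R,5S)-5-bromo-2-[(1S)-1-[(tert-butyldimethylsilyl)oxy]-2-chloroethyl]-4,4-dimethylcyclohex-2-en-1-ol | O[C@@H]1C[C@H](Br)C(C)(C)C=C1[C@H](O[Si](C)(C)C(C)(C)C)CCl
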